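**Retrosynthetic overview**
1. Target 36 ⇒ α‑methoxy enone 34. C3 is set last, by Cu–H 1,4‑reduction and protonation on the open face. 34 ⇒ keto acetate 27 by α‑oxidation and O‑methylation.
2. 27 ⇒ ketol 23. The C8–O centre comes from a chelation‑controlled syn‑1,3‑reduction, after which C4 is re‑oxidised.
3. 23 ⇒ keto aldehyde 21. A chelated titanium aldol forms the C4–C5 bond and closes the six‑membered ring (second ring) onto a cyclopentanone.
4. 21 ⇒ enone 12 ⇒ enone 5. Methyl (C7), allyl plus C3 chain (C1) and aryl (C6) are added one by one on the five‑membered ring (first ring, present from the start). Each group enters anti to its neighbour.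
5. 5 ⇒ meso‑diacetate 1. A lipase desymmetrisation fixes the absolute configuration.

Assumption: bicyclic compounds carry the locants C1 (allyl bridgehead), C2, C3, C4 (three‑carbon bridge), C5 (OMe bridgehead), C6 (aryl), C7 (methyl), C8 (one‑carbon bridge); "exo" means the face of the C2–C4 bridge turned toward C8; MeLi, Me2Zn, LDA and the aryl Grignard are bought as solutions.

**Step 1**
Reactants: 1 cis‑cyclopent‑4‑ene‑1,3‑diyl diacetate (meso)
Product: 2 (1R,4S)‑4‑hydroxycyclopent‑2‑en‑1‑yl acetate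
Conditions: lipase (Candida antarctica lipase B, immobilised, Novozym 435), MeOH, MTBE, 5 °C
Reagents that add atoms: none
Why: In this enzymatic desymmetrisation by lipase (serine hydrolase) transesterification, only the acetate on the S‑configured carbon of the achiral meso substrate is passed to methanol, which fixes 1R,4S in very high ee with a theoretical yield of 100 %.

**Step 2**
Reactants: 2 (1R,4S)‑4‑hydroxycyclopent‑2‑en‑1‑yl acetate
Product: 3 (1R,4S)‑4‑[(tert‑butyldimethylsilyl)oxy]cyclopent‑2‑en‑1‑yl acetate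
Conditions: TBSCl, imidazole, DMF, 0 °C → rt
Reagents that add atoms: tert‑butyldimethylsilyl chloride CC(C)(C)[Si](C)(C)Cl
Why: This is a standard imidazole‑promoted silylation of the free secondary alcohol and touches no stereocentre.

**Step 3**
Reactants: 3 (1R,4S)‑4‑[(tert‑butyldimethylsilyl)oxy]cyclopent‑2‑en‑1‑yl acetate
Product: 4 (1R,4S)‑4‑[(tert‑butyldimethylsilyl)oxy]cyclopent‑2‑en‑1‑ol
Conditions: K2CO3 (cat.), MeOH, 0 °C
Reagents that add atoms: none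
Why: Base‑catalysed transesterification (methanolysis) removes the acetate while the TBS ether survives.

**Step 4**
Reactants: 4 (1R,4S)‑4‑[(tert‑butyldimethylsilyl)oxy]cyclopent‑2‑en‑1‑ol
Product: 5 (S)‑4‑[(tert‑butyldimethylsilyl)oxy]cyclopent‑2‑en‑1‑one
Conditions: Dess–Martin periodinane, CH2Cl2, 0 °C → rt
Reagents that add atoms: none
Why: Dess–Martin oxidation of the allylic alcohol gives the enone, and the silyloxy‑bearing carbon keeps its S configuration.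

**Step 5**
Reactants: 5 (S)‑4‑[(tert‑butyldimethylsilyl)oxy]cyclopent‑2‑en‑1‑one; 6 allyl iodide
Product: 8 (2S,3S,4S)‑2‑allyl‑4‑[(tert‑butyldimethylsilyl)oxy]‑3‑methylcyclopentan‑1‑one, via lithium zinc enolate 7 (not isolated)
Conditions: Me2Zn + MeLi (→ LiZnMe3), THF, −78 °C; then 6, HMPA, −78 → −40 °C; aq NH4Cl
Reagents that add atoms: lithium trimethylzincate [Li+].C[Zn-](C)C, made from methyllithium [Li]C and dimethylzinc C[Zn]C
Why: In this Noyori‑type three‑component coupling the zincate delivers methyl anti to the silyloxy group (this sets C7), and the non‑equilibrating zinc enolate is allylated anti to the new methyl before β‑elimination can start.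

**Step 6**
Reactants: 8 (2S,3S,4S)‑2‑allyl‑4‑[(tert‑butyldimethylsilyl)oxy]‑3‑methylcyclopentan‑1‑one
Product: 9 (4R,5S)‑5‑allyl‑4‑methylcyclopent‑2‑en‑1‑one
Conditions: DBU, CH2Cl2, 0 °C, short time
Reagents that add atoms: none
Why: E1cB elimination of the β‑silyloxy group gives the new enone much faster than γ‑deprotonation, so the methyl‑bearing centre is kept.

**Step 7**
Reactants: 9 (4R,5S)‑5‑allyl‑4‑methylcyclopent‑2‑en‑1‑one; 10 3‑bromo‑1‑(trimethylsilyl)prop‑1‑yne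
Product: 12 (4R,5S)‑5‑allyl‑4‑methyl‑5‑[3‑(trimethylsilyl)prop‑2‑yn‑1‑yl]cyclopent‑2‑en‑1‑one, via lithium dienolate 11 (not isolated)
Conditions: LDA, THF, −78 °C; then 10, DMPU, −78 → −30 °C
Reagents that add atoms: none
Why: Kinetic α′‑deprotonation gives the flat cross‑conjugated enolate, and the reactive propargylic bromide attacks anti to the adjacent methyl, which sets quaternary C1 with allyl cis and the three‑carbon chain trans to the methyl.

**Step 8**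
Reactants: 12 (4R,5S)‑5‑allyl‑4‑methyl‑5‑[3‑(trimethylsilyl)prop‑2‑yn‑1‑yl]cyclopent‑2‑en‑1‑one; 13 (3,4‑dimethoxyphenyl)magnesium bromide
Product: 14 {[(3R,4R,5S)‑5‑allyl‑3‑(3,4‑dimethoxyphenyl)‑4‑methyl‑5‑[3‑(trimethylsilyl)prop‑2‑yn‑1‑yl]cyclopent‑1‑en‑1‑yl]oxy}trimethylsilane
Conditions: 13, CuBr·SMe2 (10 mol %), TMSCl, THF, −78 °C
Reagents that add atoms: chlorotrimethylsilane C[Si](C)(C)Cl
Why: In this TMSCl‑accelerated copper‑catalysed conjugate addition the aryl group adds anti to the neighbouring methyl (trans C6/C7), and the enolate is caught regiospecifically as its silyl ether.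

**Step 9**
Reactants: 14 silyl enol ether
Product: 17 (2S,3R,4S,5S)‑2‑allyl‑4‑(3,4‑dimethoxyphenyl)‑5‑hydroxy‑3‑methyl‑2‑[3‑(trimethylsilyl)prop‑2‑yn‑1‑yl]cyclopentan‑1‑one, via silyloxy epoxide 15 (not isolated), via silyloxy ketone 16 (not isolated)
Conditions: mCPBA (1.05 equiv), hexane/CH2Cl2, −15 °C; then 1 M HCl, THF, 0 °C
Reagents that add atoms: 3‑chloroperoxybenzoic acid OOC(=O)c1cccc(Cl)c1
Why: In this Rubottom oxidation the electron‑rich enol silane is epoxidised far faster than the allyl group and anti to the aryl group, although the C5 configuration is provisional because C5 is re‑enolised in step 14.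

**Step 10**
Reactants: 17 α‑hydroxy ketone
Product: 18 (2S,3R,4S,5S)‑2‑allyl‑4‑(3,4‑dimethoxyphenyl)‑5‑methoxy‑3‑methyl‑2‑[3‑(trimethylsilyl)prop‑2‑yn‑1‑yl]cyclopentan‑1‑one
Conditions: Me3OBF4, Proton‑sponge, 4 Å MS, CH2Cl2, rt
Reagents that add atoms: trimethyloxonium tetrafluoroborate C[O+](C)C.F[B-](F)(F)F
Why: Meerwein‑salt O‑methylation under non‑nucleophilic, non‑oxidising and essentially neutral conditions avoids α‑ketol isomerisation.

**Step 11**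
Reactants: 18 α‑methoxy ketone
Product: 19 (2S,3R,4S,5S)‑2‑allyl‑4‑(3,4‑dimethoxyphenyl)‑5‑methoxy‑3‑methyl‑2‑(prop‑2‑yn‑1‑yl)cyclopentan‑1‑one
Conditions: K2CO3 (cat.), MeOH, rt
Reagents that add atoms: none
Why: Base‑catalysed protodesilylation frees the terminal alkyne, and the only acidic centre (C5) is stereochemically irrelevant here.

**Step 12**
Reactants: 19 terminal alkyne
Product: 20 (2S,3R,4S,5S)‑2‑allyl‑4‑(3,4‑dimethoxyphenyl)‑5‑methoxy‑3‑methyl‑2‑[(E)‑3‑(4,4,5,5‑tetramethyl‑1,3,2‑dioxaborolan‑2‑yl)prop‑2‑en‑1‑yl]cyclopentan‑1‑one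
Conditions: B2pin2, CuCl (5 mol %), Xantphos (5 mol %), NaOt‑Bu (10 mol %), MeOH (2 equiv), THF, rt
Reagents that add atoms: bis(pinacolato)diboron CC1(C)OB(OC1(C)C)B1OC(C)(C)C(C)(C)O1
Why: Copper‑catalysed syn‑borylcupration and protonation (formal anti‑Markovnikov hydroboration) is selective for the alkyne and leaves the unactivated allyl group and the hindered ketone alone.

**Step 13**
Reactants: 20 alkenyl boronate
Product: 21 3‑[(1R,2R,3S,4S)‑1‑allyl‑3‑(3,4‑dimethoxyphenyl)‑4‑methoxy‑2‑methyl‑5‑oxocyclopentyl]propanal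
Conditions: NaBO3·4H2O, THF/H2O, rt
Reagents that add atoms: sodium perborate [Na+].[Na+].O[B-]1(O)OO[B-](O)(O)OO1
Why: Mild perborate oxidation of the C–B bond gives the enol, which tautomerises to the aldehyde (C4).

**Step 14**
Reactants: 21 keto aldehyde
Product: 23 (1R,4R,5R,6S,7R)‑1‑allyl‑6‑(3,4‑dimethoxyphenyl)‑4‑hydroxy‑5‑methoxy‑7‑methylbicyclo[3.2.1]octan‑8‑one, via trichlorotitanium enolate 22 (not isolated)
Conditions: TiCl4 (2.2 equiv, one being held by the veratryl ether), i‑Pr2NEt (1.2 equiv), CH2Cl2 (0.005 M), −78 → −40 °C; aq NH4Cl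
Reagents that add atoms: none
Why: In this chelation‑assisted soft enolisation and intramolecular titanium aldol, TiCl4 binds the α‑methoxy ketone so that only C5–H is removed, the tether from C1 forces C4 onto the chain face of C5 (OMe anti to aryl), and the closed Ti‑bridged transition state places O4 gauche to C8=O, giving the exo (axial) alcohol.

**Step 15**
Reactants: 23 ketol
Product: 25 (1R,4R,5R,6S,7R,8S)‑1‑allyl‑6‑(3,4‑dimethoxyphenyl)‑5‑methoxy‑7‑methylbicyclo[3.2.1]octane‑4,8‑diol, via diethylboron chelate 24 (not isolated)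
Conditions: Et2BOMe, THF/MeOH 4:1, −78 °C; NaBH4, −78 → −20 °C; AcOH; MeOH co‑evaporation
Reagents that add atoms: none
Why: In this Narasaka–Prasad syn‑1,3‑reduction boron ties the axial O4 to the C8 carbonyl on the side of the three‑carbon bridge, so external hydride must enter from the C6–C7 side and O8 ends up syn to the C2–C4 bridge (8S).

**Step 16**
Reactants: 25 diol
Product: 26 (1R,5S,6S,7R,8S)‑1‑allyl‑6‑(3,4‑dimethoxyphenyl)‑8‑hydroxy‑5‑methoxy‑7‑methylbicyclo[3.2.1]octan‑4‑one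
Conditions: Dess–Martin periodinane (1.05 equiv), CH2Cl2, 0 °C
Reagents that add atoms: none
Why: In this sterically controlled Dess–Martin oxidation C4–OH (one quaternary neighbour, exposed equatorial carbinol H) reacts well before C8–OH, which sits between two quaternary carbons.

**Step 17**
Reactants: 26 β‑hydroxy ketone
Product: 27 (1R,5S,6S,7R,8S)‑1‑allyl‑6‑(3,4‑dimethoxyphenyl)‑5‑methoxy‑7‑methyl‑4‑oxobicyclo[3.2.1]octan‑8‑yl acetate
Conditions: Ac2O, DMAP (cat.), pyridine, 40 °C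
Reagents that add atoms: acetic anhydride CC(=O)OC(C)=O
Why: DMAP‑catalysed acylation esterifies the hindered alcohol, and β‑elimination is impossible because C5 carries no hydrogen.

**Step 18**
Reactants: 27 keto acetate
Product: 28 (1S,5S,6S,7R,8S)‑1‑allyl‑6‑(3,4‑dimethoxyphenyl)‑5‑methoxy‑7‑methyl‑4‑[(trimethylsilyl)oxy]bicyclo[3.2.1]oct‑3‑en‑8‑yl acetate
Conditions: TMSOTf, Et3N, CH2Cl2, 0 °C
Reagents that add atoms: trimethylsilyl trifluoromethanesulfonate C[Si](C)(C)OS(=O)(=O)C(F)(F)F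
Why: Soft enolisation can only go toward C3 (C5 is quaternary) and tolerates the acetate, which a lithium amide would not.

**Step 19**
Reactants: 28 silyl enol ether
Product: 31 (1S,3R,5S,6S,7R,8S)‑1‑allyl‑6‑(3,4‑dimethoxyphenyl)‑3‑hydroxy‑5‑methoxy‑7‑methyl‑4‑oxobicyclo[3.2.1]octan‑8‑yl acetate, via silyloxy epoxide 29 (not isolated), via silyloxy ketone 30 (not isolated)
Conditions: mCPBA (1.05 equiv), hexane/CH2Cl2, −15 °C; then 1 M HCl, THF, 0 °C
Reagents that add atoms: 3‑chloroperoxybenzoic acid OOC(=O)c1cccc(Cl)c1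
Why: This Rubottom oxidation takes place on the exo face, away from the aryl pocket, and the C3 configuration is provisional because it is erased in step 20.

**Step 20**
Reactants: 31 α‑hydroxy ketone
Product: 33 (1R,5S,6S,7R,8S)‑1‑allyl‑6‑(3,4‑dimethoxyphenyl)‑3‑hydroxy‑5‑methoxy‑7‑methyl‑4‑oxobicyclo[3.2.1]oct‑2‑en‑8‑yl acetate, via 1,2‑diketone 32 (not isolated)
Conditions: Dess–Martin periodinane, CH2Cl2, rt; SiO2
Reagents that add atoms: none
Why: Dess–Martin oxidation gives the 1,2‑dione, which can enolise only toward C2 and settles as the single diosphenol.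

**Step 21**
Reactants: 33 diosphenol
Product: 34 (1R,5S,6S,7R,8S)‑1‑allyl‑6‑(3,4‑dimethoxyphenyl)‑3,5‑dimethoxy‑7‑methyl‑4‑oxobicyclo[3.2.1]oct‑2‑en‑8‑yl acetate
Conditions: Me2SO4, K2CO3, acetone, rt
Reagents that add atoms: dimethyl sulfate COS(=O)(=O)OC
Why: Williamson‑type O‑methylation of the acidic enol with a hard electrophile gives the α‑methoxy enone under conditions the acetate tolerates.

**Step 22**
Reactants: 34 α‑methoxy enone
Product: 36 (1S,3S,5S,6S,7R,8S)‑1‑allyl‑6‑(3,4‑dimethoxyphenyl)‑3,5‑dimethoxy‑7‑methyl‑4‑oxobicyclo[3.2.1]octan‑8‑yl acetate, via copper enolate 35 (not isolated)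
Conditions: Cu(OAc)2·H2O (5 mol %), 1,2‑bis(diphenylphosphino)benzene (5 mol %), (EtO)2MeSiH, t‑BuOH, toluene, 0 °C; pH 7 buffer
Reagents that add atoms: none
Why: In this copper hydride conjugate reduction (Stryker type) hydride adds to C2 without touching the allyl group or the ester, and bulky t‑BuOH protonates the enolate at C3 from the exo face because the endo face is closed by the C6 aryl group, leaving OMe endo (3S).

**Compound list**
1 | cis‑cyclopent‑4‑ene‑1,3‑diyl diacetate (meso) | CC(=O)O[C@@H]1C[C@H](OC(C)=O)C=C1 | starting material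
2 | (1R,4S)‑4‑hydroxycyclopent‑2‑en‑1‑yl acetate | CC(=O)O[C@@H]1C[C@H](O)C=C1 | intermediate
3 | (1R,4S)‑4‑[(tert‑butyldimethylsilyl)oxy]cyclopent‑2‑en‑1‑yl acetate | CC(=O)O[C@@H]1C[C@H](O[Si](C)(C)C(C)(C)C)C=C1 | intermediate
4 | (1R,4S)‑4‑[(tert‑butyldimethylsilyl)oxy]cyclopent‑2‑en‑1‑ol | O[C@@H]1C[C@H](O[Si](C)(C)C(C)(C)C)C=C1 | intermediate
5 | (S)‑4‑[(tert‑butyldimethylsilyl)oxy]cyclopent‑2‑en‑1‑one | O=C1C[C@H](O[Si](C)(C)C(C)(C)C)C=C1 | intermediate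
6 | allyl iodide | C=CCI | starting material
7 | lithium (3S,4S)‑4‑[(tert‑butyldimethylsilyl)oxy]‑3‑methylcyclopent‑1‑en‑1‑olate (Me2Zn complex) | [Li+].[O-]C1=C[C@H](C)[C@@H](O[Si](C)(C)C(C)(C)C)C1 | intermediate
8 | (2S,3S,4S)‑2‑allyl‑4‑[(tert‑butyldimethylsilyl)oxy]‑3‑methylcyclopentan‑1‑one | C=CC[C@@H]1C(=O)C[C@H](O[Si](C)(C)C(C)(C)C)[C@H]1C | intermediate
9 | (4R,5S)‑5‑allyl‑4‑methylcyclopent‑2‑en‑1‑one | C=CC[C@@H]1C(=O)C=C[C@H]1C | intermediate
10 | 3‑bromo‑1‑(trimethylsilyl)prop‑1‑yne | C[Si](C)(C)C#CCBr | starting material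
11 | lithium (3R)‑2‑allyl‑3‑methylcyclopenta‑1,4‑dien‑1‑olate | [Li+].[O-]C1=C(CC=C)[C@H](C)C=C1 | intermediate
12 | (4R,5S)‑5‑allyl‑4‑methyl‑5‑[3‑(trimethylsilyl)prop‑2‑yn‑1‑yl]cyclopent‑2‑en‑1‑one | C=CC[C@@]1(CC#C[Si](C)(C)C)C(=O)C=C[C@H]1C | intermediate
13 | (3,4‑dimethoxyphenyl)magnesium bromide | COc1ccc([Mg]Br)cc1OC | starting material
14 | {[(3R,4R,5S)‑5‑allyl‑3‑(3,4‑dimethoxyphenyl)‑4‑methyl‑5‑[3‑(trimethylsilyl)prop‑2‑yn‑1‑yl]cyclopent‑1‑en‑1‑yl]oxy}trimethylsilane | C=CC[C@@]1(CC#C[Si](C)(C)C)C(O[Si](C)(C)C)=C[C@H](c2ccc(OC)c(OC)c2)[C@H]1C | intermediate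
15 | epoxide of 14 (oxygen anti to the aryl group) | C=CC[C@@]1(CC#C[Si](C)(C)C)[C@@]2(O[Si](C)(C)C)O[C@H]2[C@H](c3ccc(OC)c(OC)c3)[C@H]1C | intermediate
16 | 5‑O‑trimethylsilyl ether of 17 | C=CC[C@@]1(CC#C[Si](C)(C)C)C(=O)[C@@H](O[Si](C)(C)C)[C@H](c2ccc(OC)c(OC)c2)[C@H]1C | intermediate
17 | (2S,3R,4S,5S)‑2‑allyl‑4‑(3,4‑dimethoxyphenyl)‑5‑hydroxy‑3‑methyl‑2‑[3‑(trimethylsilyl)prop‑2‑yn‑1‑yl]cyclopentan‑1‑one | C=CC[C@@]1(CC#C[Si](C)(C)C)C(=O)[C@@H](O)[C@H](c2ccc(OC)c(OC)c2)[C@H]1C | intermediate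
18 | (2S,3R,4S,5S)‑2‑allyl‑4‑(3,4‑dimethoxyphenyl)‑5‑methoxy‑3‑methyl‑2‑[3‑(trimethylsilyl)prop‑2‑yn‑1‑yl]cyclopentan‑1‑one | C=CC[C@@]1(CC#C[Si](C)(C)C)C(=O)[C@@H](OC)[C@H](c2ccc(OC)c(OC)c2)[C@H]1C | intermediate
19 | (2S,3R,4S,5S)‑2‑allyl‑4‑(3,4‑dimethoxyphenyl)‑5‑methoxy‑3‑methyl‑2‑(prop‑2‑yn‑1‑yl)cyclopentan‑1‑one | C=CC[C@@]1(CC#C)C(=O)[C@@H](OC)[C@H](c2ccc(OC)c(OC)c2)[C@H]1C | intermediate
20 | (2S,3R,4S,5S)‑2‑allyl‑4‑(3,4‑dimethoxyphenyl)‑5‑methoxy‑3‑methyl‑2‑[(E)‑3‑(pinacolboryl)prop‑2‑en‑1‑yl]cyclopentan‑1‑one | C=CC[C@@]1(C/C=C/B2OC(C)(C)C(C)(C)O2)C(=O)[C@@H](OC)[C@H](c2ccc(OC)c(OC)c2)[C@H]1C | intermediate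
21 | 3‑[(1R,2R,3S,4S)‑1‑allyl‑3‑(3,4‑dimethoxyphenyl)‑4‑methoxy‑2‑methyl‑5‑oxocyclopentyl]propanal | C=CC[C@@]1(CCC=O)C(=O)[C@@H](OC)[C@H](c2ccc(OC)c(OC)c2)[C@H]1C | intermediate
22 | trichlorotitanium enolate of 21 (C8–O–Ti, C8=C5) | C=CC[C@@]1(CCC=O)C(O[Ti](Cl)(Cl)Cl)=C(OC)[C@H](c2ccc(OC)c(OC)c2)[C@H]1C | intermediate
23 | (1R,4R,5R,6S,7R)‑1‑allyl‑6‑(3,4‑dimethoxyphenyl)‑4‑hydroxy‑5‑methoxy‑7‑methylbicyclo[3.2.1]octan‑8‑one (4‑OH exo) | C=CC[C@]12CC[C@@H](O)[C@](OC)([C@H](c3ccc(OC)c(OC)c3)[C@H]1C)C2=O | intermediate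
24 | O4‑diethylboryl derivative of 23 (boron also bound to O8) | C=CC[C@]12CC[C@@H](OB(CC)CC)[C@](OC)([C@H](c3ccc(OC)c(OC)c3)[C@H]1C)C2=O | intermediate
25 | (1R,4R,5R,6S,7R,8S)‑1‑allyl‑6‑(3,4‑dimethoxyphenyl)‑5‑methoxy‑7‑methylbicyclo[3.2.1]octane‑4,8‑diol | C=CC[C@]12CC[C@@H](O)[C@](OC)([C@H](c3ccc(OC)c(OC)c3)[C@H]1C)[C@H]2O | intermediate
26 | (1R,5S,6S,7R,8S)‑1‑allyl‑6‑(3,4‑dimethoxyphenyl)‑8‑hydroxy‑5‑methoxy‑7‑methylbicyclo[3.2.1]octan‑4‑one | C=CC[C@]12CCC(=O)[C@](OC)([C@H](c3ccc(OC)c(OC)c3)[C@H]1C)[C@H]2O | intermediate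
27 | (1R,5S,6S,7R,8S)‑1‑allyl‑6‑(3,4‑dimethoxyphenyl)‑5‑methoxy‑7‑methyl‑4‑oxobicyclo[3.2.1]octan‑8‑yl acetate | C=CC[C@]12CCC(=O)[C@](OC)([C@H](c3ccc(OC)c(OC)c3)[C@H]1C)[C@H]2OC(C)=O | intermediate
28 | (1S,5S,6S,7R,8S)‑1‑allyl‑6‑(3,4‑dimethoxyphenyl)‑5‑methoxy‑7‑methyl‑4‑[(trimethylsilyl)oxy]bicyclo[3.2.1]oct‑3‑en‑8‑yl acetate | C=CC[C@]12CC=C(O[Si](C)(C)C)[C@](OC)([C@H](c3ccc(OC)c(OC)c3)[C@H]1C)[C@H]2OC(C)=O | intermediate
29 | exo‑3,4‑epoxide of 28 | C=CC[C@]12C[C@H]3O[C@@]3(O[Si](C)(C)C)[C@](OC)([C@H](c4ccc(OC)c(OC)c4)[C@H]1C)[C@H]2OC(C)=O | intermediate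
30 | 3‑O‑trimethylsilyl ether of 31 | C=CC[C@]12C[C@@H](O[Si](C)(C)C)C(=O)[C@](OC)([C@H](c3ccc(OC)c(OC)c3)[C@H]1C)[C@H]2OC(C)=O | intermediate
31 | (1S,3R,5S,6S,7R,8S)‑1‑allyl‑6‑(3,4‑dimethoxyphenyl)‑3‑hydroxy‑5‑methoxy‑7‑methyl‑4‑oxobicyclo[3.2.1]octan‑8‑yl acetate | C=CC[C@]12C[C@@H](O)C(=O)[C@](OC)([C@H](c3ccc(OC)c(OC)c3)[C@H]1C)[C@H]2OC(C)=O | intermediate
32 | (1S,5S,6S,7R,8S)‑1‑allyl‑6‑(3,4‑dimethoxyphenyl)‑5‑methoxy‑7‑methyl‑3,4‑dioxobicyclo[3.2.1]octan‑8‑yl acetate | C=CC[C@]12CC(=O)C(=O)[C@](OC)([C@H](c3ccc(OC)c(OC)c3)[C@H]1C)[C@H]2OC(C)=O | intermediate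
33 | (1R,5S,6S,7R,8S)‑1‑allyl‑6‑(3,4‑dimethoxyphenyl)‑3‑hydroxy‑5‑methoxy‑7‑methyl‑4‑oxobicyclo[3.2.1]oct‑2‑en‑8‑yl acetate | C=CC[C@]12C=C(O)C(=O)[C@](OC)([C@H](c3ccc(OC)c(OC)c3)[C@H]1C)[C@H]2OC(C)=O | intermediate
34 | (1R,5S,6S,7R,8S)‑1‑allyl‑6‑(3,4‑dimethoxyphenyl)‑3,5‑dimethoxy‑7‑methyl‑4‑oxobicyclo[3.2.1]oct‑2‑en‑8‑yl acetate | C=CC[C@]12C=C(OC)C(=O)[C@](OC)([C@H](c3ccc(OC)c(OC)c3)[C@H]1C)[C@H]2OC(C)=O | intermediate
35 | copper(I) enolate from 34 (C4–O–Cu, C3=C4) | C=CC[C@]12CC(OC)=C(O[Cu])[C@](OC)([C@H](c3ccc(OC)c(OC)c3)[C@H]1C)[C@H]2OC(C)=O | intermediate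
36 | (1S,3S,5S,6S,7R,8S)‑1‑allyl‑6‑(3,4‑dimethoxyphenyl)‑3,5‑dimethoxy‑7‑methyl‑4‑oxobicyclo[3.2.1]octan‑8‑yl acetate | C=CC[C@]12C[C@H](OC)C(=O)[C@](OC)([C@H](c3ccc(OC)c(OC)c3)[C@H]1C)[C@H]2OC(C)=O | target

**Step count:** 22 steps in total. The longest linear sequence is 22 steps (1 → 36); compounds 6, 10 and 13 are purchased.

**Steps most likely to fail**

*Step 14 (aldol closure to the quaternary C5, cis to the aryl group).* The amine may also enolise the aldehyde, or the ring closure may reverse. The fallback separates enolate formation from aldehyde release and sets out from 20. TESOTf/Et3N converts the ketone into the triethylsilyl enol ether F1. Anhydrous Me3NO then oxidises the alkenyl boronate, and a neutral aqueous work‑up gives the enol‑silane aldehyde F2. TiCl4 alone at −78 °C exchanges silicon for titanium, so the same enolate 22 forms with no base present and closes through the same chelated transition state. This path returns to the route at 23.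

*Step 15 (facial control at C8).* The hydride must enter past the exo C7 methyl, so the chelate may react too slowly, or the unchelated ketone may leak to the 8‑epimer. The fallback replaces chelation by steric shielding and sets out from 23. TBSOTf/2,6‑lutidine gives the 4‑O‑TBS ketone F3, whose axial silyl ether covers the bridge‑side face of C8=O. LiAlH4 then delivers hydride from the open side to give the 8S alcohol F4. Ac2O/DMAP gives the silyl ether acetate F5, and HF·pyridine (acidic, to suppress 1,3‑acyl shift) gives the 4‑hydroxy 8‑acetate F6. Immediate Dess–Martin oxidation of F6 returns to the route at 27.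

*Step 22 (1,4‑reduction at the neopentyl C2 and kinetic protonation at C3).* Possible failures are sluggish hydride transfer, over‑reduction of C4=O, or epimerisation of the base‑labile product to the 3‑epimer. The fallback avoids hydride chemistry and sets out from 31. Me3OBF4/Proton‑sponge gives the exo methyl ether (3‑epi‑36) F7. TMSOTf/Et3N turns it into the trimethylsilyl enol ether F8. Et3N·3HF/AcOH at −78 °C releases the enol and protonates it from the exo face. This path returns to the route at 36.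

**Further compounds**
F1 | step 14 | triethylsilyl enol ether of 20 | C=CC[C@@]1(C/C=C/B2OC(C)(C)C(C)(C)O2)C(O[Si](CC)(CC)CC)=C(OC)[C@H](c2ccc(OC)c(OC)c2)[C@H]1C
F2 | step 14 | triethylsilyl enol ether of 21 (free aldehyde) | C=CC[C@@]1(CCC=O)C(O[Si](CC)(CC)CC)=C(OC)[C@H](c2ccc(OC)c(OC)c2)[C@H]1C
F3 | step 15 | 4‑O‑tert‑butyldimethylsilyl ether of 23 | C=CC[C@]12CC[C@@H](O[Si](C)(C)C(C)(C)C)[C@](OC)([C@H](c3ccc(OC)c(OC)c3)[C@H]1C)C2=O
F4 | step 15 | 4‑O‑tert‑butyldimethylsilyl ether of 25 (8S alcohol) | C=CC[C@]12CC[C@@H](O[Si](C)(C)C(C)(C)C)[C@](OC)([C@H](c3ccc(OC)c(OC)c3)[C@H]1C)[C@H]2O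
F5 | step 15 | 8‑acetate of F4 | C=CC[C@]12CC[C@@H](O[Si](C)(C)C(C)(C)C)[C@](OC)([C@H](c3ccc(OC)c(OC)c3)[C@H]1C)[C@H]2OC(C)=O
F6 | step 15 | 8‑O‑acetyl derivative of 25 (4‑OH free) | C=CC[C@]12CC[C@@H](O)[C@](OC)([C@H](c3ccc(OC)c(OC)c3)[C@H]1C)[C@H]2OC(C)=O
F7 | step 22 | 3‑epi‑36 (3R, OMe exo) | C=CC[C@]12C[C@@H](OC)C(=O)[C@](OC)([C@H](c3ccc(OC)c(OC)c3)[C@H]1C)[C@H]2OC(C)=O
F8 | step 22 | trimethylsilyl enol ether of F7 (C3=C4) | C=CC[C@]12CC(OC)=C(O[Si](C)(C)C)[C@](OC)([C@H](c3ccc(OC)c(OC)c3)[C@H]1C)[C@H]2OC(C)=O
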